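**Strategy.** The plan rests on disconnecting the aryl ether bond O1–C8a of ring C. The C4 carbonyl sits ortho to C8a on ring A, so a fluorine at C8a is activated for addition–elimination, while the C5 and C7 oxygens are meta to C8a and do not cancel this activation. The key step is therefore an intramolecular SNAr: the C2 alkoxide of an open-chain, enantioenriched (S)-β-hydroxy ketone (from a catalytic asymmetric Mukaiyama aldol) displaces fluoride and closes the dihydropyranone ring with the C2 configuration retained. The same fluorine earlier directs the regioselective magnesiation that brings in the (R)-lavandulyl chain, built by Evans deconjugative alkylation.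

Key step: step 13

Remark 1: flavanone numbering (O1, C2, C3, C4, C4a, C5–C8, C8a; primed numbers for ring B) is used throughout.
Remark 2: the lavandulyl stereocentre is not touched after step 2; its descriptor changes from S (7, 8, 9, 15) to R (16 onward) only because the CIP priorities change when CH2–O/CH2–I becomes CH2–aryl.
Remark 3 (assumption for step 12): the (R,R)-bisphosphoramide·SiCl4 system is taken to add nucleophiles to the Re face of aryl aldehydes, so the (S,S)-catalyst is specified for the Si-face addition that gives the (S)-carbinol.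

Step 1
Reactants: 1 (S)-4-benzyl-2-oxazolidinone; 2 3-methylbut-2-enoyl chloride
Product: 4 (S)-4-benzyl-3-(3-methylbut-2-enoyl)oxazolidin-2-one, via lithium oxazolidinide 3 (not isolated)
Conditions: n-BuLi, THF, −78 °C; then 2, −78 → 0 °C
Reagents that add atoms: none
Why: N-acylation of the lithiated oxazolidinone by the acid chloride (Evans imide formation) should be clean because no amine base is present that could turn the acid chloride into a vinylketene.

Step 2
Reactants: 4 (S)-4-benzyl-3-(3-methylbut-2-enoyl)oxazolidin-2-one; 5 prenyl bromide (1-bromo-3-methylbut-2-ene)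
Product: 7 (S)-4-benzyl-3-[(2S)-5-methyl-2-(prop-1-en-2-yl)hex-4-enoyl]oxazolidin-2-one, via sodium Z-dienolate 6 (not isolated)
Conditions: NaHMDS, THF, −78 °C; then 5, −78 → −40 °C
Reagents that add atoms: none
Why: Evans deconjugative alkylation: γ-deprotonation gives the chelated Z-dienolate, which should be alkylated at C-α by the allylic bromide on the face opposite the C4 benzyl group, setting the (2S) centre and moving the alkene out of conjugation to form the isopropenyl group.

Step 3
Reactants: 7 (S)-4-benzyl-3-[(2S)-5-methyl-2-(prop-1-en-2-yl)hex-4-enoyl]oxazolidin-2-one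
Product: 8 (S)-lavandulol [(2S)-5-methyl-2-(prop-1-en-2-yl)hex-4-en-1-ol]
Conditions: LiBH4, MeOH (1 equiv), Et2O, 0 °C
Reagents that add atoms: none
Why: reductive cleavage of the imide by lithium borohydride should give the primary alcohol without enolising the α-stereocentre, and the auxiliary is recovered.

Step 4
Reactants: 8 (S)-lavandulol
Product: 9 (S)-lavandulyl iodide [(3S)-3-(iodomethyl)-2,6-dimethylhepta-1,5-diene]
Conditions: I2, PPh3, imidazole, CH2Cl2, 0 °C → rt
Reagents that add atoms: iodine, II
Why: Appel iodination is an SN2 displacement at the primary carbon, so the adjacent stereocentre is untouched and the buffered medium should spare both alkenes.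

Step 5
Reactants: 10 2,6-difluoro-4-hydroxybenzonitrile
Product: 11 2,6-difluoro-4-(methoxymethoxy)benzonitrile
Conditions: MOMCl, i-Pr2NEt, CH2Cl2, 0 °C → rt
Reagents that add atoms: chloromethyl methyl ether, COCCl
Why: O-alkylation of the acidic phenol gives a MOM ether that survives every later basic step and helps direct the metalation in step 7.

Step 6
Reactants: 11 2,6-difluoro-4-(methoxymethoxy)benzonitrile
Product: 12 2-fluoro-6-methoxy-4-(methoxymethoxy)benzonitrile
Conditions: NaOMe (1.05 equiv), THF–MeOH, 0 °C → rt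
Reagents that add atoms: sodium methoxide, C[O-].[Na+]
Why: SNAr ortho to the nitrile: the two fluorines are equivalent by symmetry, so there is no regiochemical question, and the first methoxy group should deactivate the ring towards a second substitution.

Step 7
Reactants: 12 2-fluoro-6-methoxy-4-(methoxymethoxy)benzonitrile
Product: 14 2-fluoro-3-iodo-6-methoxy-4-(methoxymethoxy)benzonitrile, via arylmagnesium chloride 13 (not isolated)
Conditions: TMPMgCl·LiCl, THF, −20 → 0 °C; then I2, −20 °C → rt
Reagents that add atoms: iodine, II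
Why: directed magnesiation should occur at C3–H, the most acidic ring C–H (flanked by fluorine and the chelating MOM ether) and not at C5–H between two ethers; the nitrile tolerates the amide base, and iodinolysis fixes the position.

Step 8
Reactants: 9 (S)-lavandulyl iodide; 14 2-fluoro-3-iodo-6-methoxy-4-(methoxymethoxy)benzonitrile
Product: 16 2-fluoro-6-methoxy-4-(methoxymethoxy)-3-[(2R)-5-methyl-2-(prop-1-en-2-yl)hex-4-en-1-yl]benzonitrile, via (S)-lavandulylzinc iodide 15 (not isolated)
Conditions: 9, Zn dust, LiCl, THF, 35 °C; then 14, Pd(OAc)2 (2 mol%), SPhos (4 mol%), THF, rt → 45 °C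
Reagents that add atoms: none
Why: Negishi sp3–sp2 coupling: zinc insertion into the primary iodide leaves the β-stereocentre intact, a bulky biarylphosphine should couple the primary alkylzinc with the di-ortho-substituted aryl iodide faster than β-hydride elimination, and the nitrile and aryl fluoride are inert.

Step 9
Reactants: 16 2-fluoro-6-methoxy-4-(methoxymethoxy)-3-[(2R)-5-methyl-2-(prop-1-en-2-yl)hex-4-en-1-yl]benzonitrile
Product: 19 1-{2-fluoro-6-methoxy-4-(methoxymethoxy)-3-[(2R)-5-methyl-2-(prop-1-en-2-yl)hex-4-en-1-yl]phenyl}ethan-1-one, via N-lithio ketimine 17 (not isolated), via N–H ketimine 18 (not isolated)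
Conditions: MeLi, THF, −78 → 0 °C; then AcOH–H2O–THF, rt
Reagents that add atoms: methyllithium, [Li]C; water, O
Why: organolithium addition to the nitrile stops at the N-lithio ketimine, and mildly acidic hydrolysis should give the methyl ketone without cleaving the MOM ether.

Step 10
Reactants: 19 1-{2-fluoro-6-methoxy-4-(methoxymethoxy)-3-[(2R)-5-methyl-2-(prop-1-en-2-yl)hex-4-en-1-yl]phenyl}ethan-1-one
Product: 21 trimethylsilyl enol ether of 19, via lithium enolate 20 (not isolated)
Conditions: LiHMDS, THF, −78 °C; TMSCl, −78 → 0 °C; non-aqueous work-up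
Reagents that add atoms: chlorotrimethylsilane, C[Si](C)(C)Cl
Why: kinetic enolisation of the methyl ketone and O-silylation give the nucleophile for the Mukaiyama aldol, and the aryl fluoride cannot be reached by the enolate oxygen.

Step 11
Reactants: 22 4-hydroxy-2-methoxybenzaldehyde
Product: 23 2-methoxy-4-(methoxymethoxy)benzaldehyde
Conditions: MOMCl, i-Pr2NEt, CH2Cl2, 0 °C → rt
Reagents that add atoms: chloromethyl methyl ether, COCCl
Why: O-alkylation masks the 4'-phenol, whose phenoxide would otherwise promote quinone-methide-type loss of the benzylic oxygen in the basic key step.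

Step 12
Reactants: 21 trimethylsilyl enol ether of 19; 23 2-methoxy-4-(methoxymethoxy)benzaldehyde
Product: 25 (3S)-1-{2-fluoro-6-methoxy-4-(methoxymethoxy)-3-[(2R)-5-methyl-2-(prop-1-en-2-yl)hex-4-en-1-yl]phenyl}-3-hydroxy-3-[2-methoxy-4-(methoxymethoxy)phenyl]propan-1-one, via trichlorosilyl aldolate 24 (not isolated)
Conditions: SiCl4 (1.5 equiv), (S,S)-binaphthyldiamine-derived bisphosphoramide (5 mol%), i-Pr2NEt (10 mol%), CH2Cl2, −78 °C; then sat. aq. NaHCO3
Reagents that add atoms: none
Why: Lewis-base-activated SiCl4 Mukaiyama aldol, established for silyl enol ethers of aryl methyl ketones with aromatic aldehydes: the chiral phosphoramide-bound trichlorosilyl cation binds the aldehyde and should expose its Si face to the enol ether in an open transition state, so the catalyst sets the (3S) carbinol.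

Step 13
Reactants: 25 (3S)-β-hydroxy ketone
Product: 27 (2S)-5-methoxy-7-(methoxymethoxy)-2-[2-methoxy-4-(methoxymethoxy)phenyl]-8-[(2R)-5-methyl-2-(prop-1-en-2-yl)hex-4-en-1-yl]chroman-4-one, via sodium alkoxide 26 (not isolated)
Conditions: NaH (1.1 equiv), THF–DMF (9:1), 0 °C → rt; AcOH quench at 0 °C
Reagents that add atoms: none
Why: Sodium hydride deprotonates the C2 hydroxyl, and the alkoxide 26 attacks C8a, which carries fluorine ortho to the C4 ketone on ring A; addition–elimination through a Meisenheimer-type σ-complex, with the charge taken up by the carbonyl, expels fluoride (intramolecular SNAr O-arylation, the known way from 3-hydroxy-1-(2-fluoroaryl)propan-1-ones to chroman-4-ones). Ring C closes in a 6-exo-trig mode (C8a=C8 counted as the exocyclic bond), and the forming ring holds the carbonyl in the plane of ring A, so its activation is fully available in the transition state. No new stereocentre is formed: C2 keeps its (S) configuration because only the O–H bond of the carbinol is broken, and the lavandulyl centre is remote. The step needs chemoselectivity for O-arylation over retro-aldol cleavage and E1cB dehydration of the aldolate; kinetic O–H deprotonation with a slight excess of non-nucleophilic base at 0 °C, the high effective molarity of the six-membered closure and fluoride as the best SNAr leaving group should secure it. Regiochemistry is unambiguous because C8a is the only ring carbon with a leaving group, the C5 methoxy and C7 MOM ether being meta to it and inert.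

Step 14
Reactants: 27 bis-MOM flavanone
Product: 28 (2S)-2'-methoxykurarinone [(2S)-7-hydroxy-2-(4-hydroxy-2-methoxyphenyl)-5-methoxy-8-[(2R)-5-methyl-2-(prop-1-en-2-yl)hex-4-en-1-yl]chroman-4-one]
Conditions: 3 M aq. HCl–MeOH (1:10), 40 °C
Reagents that add atoms: none
Why: acid-catalysed acetal exchange transfers both methoxymethyl groups to methanol and frees the two phenols; dilute acid at mild temperature should leave the two alkenes and the C2 centre untouched.

**Compound list**
1 | (S)-4-benzyl-2-oxazolidinone | O=C1N[C@@H](Cc2ccccc2)CO1 | starting material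
2 | 3-methylbut-2-enoyl chloride | CC(C)=CC(=O)Cl | starting material
3 | lithium (S)-4-benzyl-2-oxooxazolidin-3-ide (formed in the flask) | [Li]N1[C@@H](Cc2ccccc2)COC1=O | intermediate
4 | (S)-4-benzyl-3-(3-methylbut-2-enoyl)oxazolidin-2-one | CC(C)=CC(=O)N1[C@@H](Cc2ccccc2)COC1=O | intermediate
5 | prenyl bromide (1-bromo-3-methylbut-2-ene) | CC(C)=CCBr | starting material
6 | sodium Z-dienolate of 4 (formed in the flask) | [Na+].C=C(C)/C=C(\[O-])N1[C@@H](Cc2ccccc2)COC1=O | intermediate
7 | (S)-4-benzyl-3-[(2S)-5-methyl-2-(prop-1-en-2-yl)hex-4-enoyl]oxazolidin-2-one | C=C(C)[C@H](CC=C(C)C)C(=O)N1[C@@H](Cc2ccccc2)COC1=O | intermediate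
8 | (S)-lavandulol, (2S)-5-methyl-2-(prop-1-en-2-yl)hex-4-en-1-ol | C=C(C)[C@H](CC=C(C)C)CO | intermediate
9 | (S)-lavandulyl iodide, (3S)-3-(iodomethyl)-2,6-dimethylhepta-1,5-diene | C=C(C)[C@H](CC=C(C)C)CI | intermediate
10 | 2,6-difluoro-4-hydroxybenzonitrile | N#Cc1c(F)cc(O)cc1F | starting material
11 | 2,6-difluoro-4-(methoxymethoxy)benzonitrile | N#Cc1c(F)cc(OCOC)cc1F | intermediate
12 | 2-fluoro-6-methoxy-4-(methoxymethoxy)benzonitrile | N#Cc1c(F)cc(OCOC)cc1OC | intermediate
13 | [3-cyano-2-fluoro-4-methoxy-6-(methoxymethoxy)phenyl]magnesium chloride (formed in the flask) | N#Cc1c(F)c([Mg]Cl)c(OCOC)cc1OC | intermediate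
14 | 2-fluoro-3-iodo-6-methoxy-4-(methoxymethoxy)benzonitrile | N#Cc1c(F)c(I)c(OCOC)cc1OC | intermediate
15 | (S)-lavandulylzinc iodide (formed in the flask) | C=C(C)[C@H](CC=C(C)C)C[Zn]I | intermediate
16 | 2-fluoro-6-methoxy-4-(methoxymethoxy)-3-[(2R)-5-methyl-2-(prop-1-en-2-yl)hex-4-en-1-yl]benzonitrile | C=C(C)[C@H](CC=C(C)C)Cc1c(OCOC)cc(OC)c(C#N)c1F | intermediate
17 | N-lithio ketimine from 16 and MeLi (formed in the flask) | C=C(C)[C@H](CC=C(C)C)Cc1c(OCOC)cc(OC)c(C(C)=N[Li])c1F | intermediate
18 | N–H ketimine (formed in the flask) | C=C(C)[C@H](CC=C(C)C)Cc1c(OCOC)cc(OC)c(C(C)=N)c1F | intermediate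
19 | 1-{2-fluoro-6-methoxy-4-(methoxymethoxy)-3-[(2R)-5-methyl-2-(prop-1-en-2-yl)hex-4-en-1-yl]phenyl}ethan-1-one | C=C(C)[C@H](CC=C(C)C)Cc1c(OCOC)cc(OC)c(C(C)=O)c1F | intermediate
20 | lithium enolate of 19 (formed in the flask) | C=C(C)[C@H](CC=C(C)C)Cc1c(OCOC)cc(OC)c(C(=C)O[Li])c1F | intermediate
21 | trimethylsilyl enol ether of 19 | C=C(C)[C@H](CC=C(C)C)Cc1c(OCOC)cc(OC)c(C(=C)O[Si](C)(C)C)c1F | intermediate
22 | 4-hydroxy-2-methoxybenzaldehyde | O=Cc1ccc(O)cc1OC | starting material
23 | 2-methoxy-4-(methoxymethoxy)benzaldehyde | O=Cc1ccc(OCOC)cc1OC | intermediate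
24 | (3S)-trichlorosilyl aldolate (formed in the flask) | C=C(C)[C@H](CC=C(C)C)Cc1c(OCOC)cc(OC)c(C(=O)C[C@H](O[Si](Cl)(Cl)Cl)c2ccc(OCOC)cc2OC)c1F | intermediate
25 | (3S)-1-{2-fluoro-6-methoxy-4-(methoxymethoxy)-3-[(2R)-5-methyl-2-(prop-1-en-2-yl)hex-4-en-1-yl]phenyl}-3-hydroxy-3-[2-methoxy-4-(methoxymethoxy)phenyl]propan-1-one | C=C(C)[C@H](CC=C(C)C)Cc1c(OCOC)cc(OC)c(C(=O)C[C@H](O)c2ccc(OCOC)cc2OC)c1F | intermediate
26 | sodium alkoxide of 25 (formed in the flask) | [Na+].C=C(C)[C@H](CC=C(C)C)Cc1c(OCOC)cc(OC)c(C(=O)C[C@H]([O-])c2ccc(OCOC)cc2OC)c1F | intermediate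
27 | (2S)-5-methoxy-7-(methoxymethoxy)-2-[2-methoxy-4-(methoxymethoxy)phenyl]-8-[(2R)-5-methyl-2-(prop-1-en-2-yl)hex-4-en-1-yl]chroman-4-one | C=C(C)[C@H](CC=C(C)C)Cc1c(OCOC)cc(OC)c2c1O[C@H](c1ccc(OCOC)cc1OC)CC2=O | intermediate
28 | (2S)-2'-methoxykurarinone | C=C(C)[C@H](CC=C(C)C)Cc1c(O)cc(OC)c2c1O[C@H](c1ccc(O)cc1OC)CC2=O | target

**Step count and risks**

Total step count: 14. Longest linear sequence: 10 steps (steps 1–4, 8, 9, 10, 12, 13, 14, from (S)-4-benzyl-2-oxazolidinone); the arene line from 2,6-difluoro-4-hydroxybenzonitrile is 9 steps.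

Most likely to fail:

1. Step 13 (key step). The aldolate may fragment by retro-aldol (loss of material and, after re-addition, erosion of configuration at C2) or dehydrate by E1cB faster than it attacks the electron-rich fluoroarene. Fallback: the fallback sets out from 25. Dess–Martin oxidation gives the 1,3-diketone F1. With K2CO3 in DMF at 60 °C the enolate oxygen displaces the same fluoride (same O1–C8a bond, no stereocentre at risk, classical flavone closure) to give the bis-MOM flavone F2. Copper hydride-catalysed asymmetric 1,4-reduction (Cu(OAc)2, the DTBM-SEGPHOS enantiomer that delivers hydride to the Re face of C2, (EtO)2MeSiH, t-BuOH, toluene) then sets C2, leaves the isolated alkenes alone and comes back to the route at 27.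

2. Step 12. Facial selectivity may be poor or conversion low, because the electron-rich ortho-methoxy aldehyde may bind the silicon Lewis acid weakly or in a chelated mode and the hindered enol ether adds slowly. Fallback: the fallback sets out from 19 and 23. Claisen–Schmidt condensation (Ba(OH)2·8H2O, MeOH, rt) gives the (E)-chalcone F3. Copper-catalysed enantioselective conjugate borylation (CuCl, NaOt-Bu, a Josiphos-type ligand chosen for boron delivery to the Si face of C-β, B2pin2, MeOH, THF) gives the (S)-β-boryl ketone F4. Oxidation with NaBO3·4H2O, which proceeds with retention, comes back to the route at 25.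

3. Step 8. Oxidative addition and transmetalation at the di-ortho-substituted iodide may be slow, so that protodezincation or β-hydride elimination of the alkylpalladium species takes over; zinc insertion may also stall. Fallback (polarity reversal): from 8, tosylation (TsCl, pyridine, 0 °C) gives (S)-lavandulyl tosylate F5. From 12, magnesiation as in step 7 gives 13, which is alkylated by F5 under copper catalysis (Li2CuCl4, 3 mol%, THF, 0 °C → rt; SN2-type Grignard alkylation) and comes back to the route at 16, bypassing 9, 14 and 15.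

**Further compounds**
F1 | step 13 | 1-{2-fluoro-6-methoxy-4-(methoxymethoxy)-3-[(2R)-5-methyl-2-(prop-1-en-2-yl)hex-4-en-1-yl]phenyl}-3-[2-methoxy-4-(methoxymethoxy)phenyl]propane-1,3-dione | C=C(C)[C@H](CC=C(C)C)Cc1c(OCOC)cc(OC)c(C(=O)CC(=O)c2ccc(OCOC)cc2OC)c1F
F2 | step 13 | 5-methoxy-7-(methoxymethoxy)-2-[2-methoxy-4-(methoxymethoxy)phenyl]-8-[(2R)-5-methyl-2-(prop-1-en-2-yl)hex-4-en-1-yl]-4H-chromen-4-one | C=C(C)[C@H](CC=C(C)C)Cc1c(OCOC)cc(OC)c2c1oc(-c1ccc(OCOC)cc1OC)cc2=O
F3 | step 12 | (E)-1-{2-fluoro-6-methoxy-4-(methoxymethoxy)-3-[(2R)-5-methyl-2-(prop-1-en-2-yl)hex-4-en-1-yl]phenyl}-3-[2-methoxy-4-(methoxymethoxy)phenyl]prop-2-en-1-one | C=C(C)[C@H](CC=C(C)C)Cc1c(OCOC)cc(OC)c(C(=O)/C=C/c2ccc(OCOC)cc2OC)c1F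
F4 | step 12 | (3S)-β-(pinacolboryl) ketone corresponding to 25 | C=C(C)[C@H](CC=C(C)C)Cc1c(OCOC)cc(OC)c(C(=O)C[C@H](B3OC(C)(C)C(C)(C)O3)c2ccc(OCOC)cc2OC)c1F
F5 | step 8 | (S)-lavandulyl 4-methylbenzenesulfonate | C=C(C)[C@H](CC=C(C)C)COS(=O)(=O)c1ccc(C)cc1
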